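**Retrosynthetic overview**
1. Ring order: the ten-membered carbocycle (ring A, C1–C10) is closed first at C5–C6 by alkenyl iodide/aldehyde coupling with CrCl2/NiCl2. The γ-lactone (ring B, O–C6–C7–C11–C12) follows by oxidative lactonisation of O6–H onto C12. The O9 acetate and free O15–H come last.
2. Key disconnection: C1–C2 and C9–C10 are made in one flask from a C2 alkylcopper, methyl propiolate and the C9 aldehyde. It rests on C10 being the α-carbon of the C1=C10–C14 enoate, bonded to carbinol C9 and to C1, whose substituent C2 is cis to C9 (the ring-cis 1(10)-alkene of ring A).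
3. Iodide (C2–C5, C15): anti-vinylmagnesiation of 3-(trimethylsilyl)propargyl alcohol, hydroboration, iodination. The C5–SiMe3 group is the latent C5 iodide.
4. Aldehyde (C6–C9, C11–C13): indium Barbier union of a Morita–Baylis–Hillman-derived allyl bromide with (R)-glyceraldehyde acetonide sets C7 and C8. C9 is freed by glycol cleavage.

Key step: step 12

Remark: atoms carry germacrane numbers (ring C1–C10; C11–C13 the methylene-lactone carbons; C14 the ester carbon on C10; C15 the hydroxymethyl carbon on C4). C6 is carried as a 1,3-dioxolane and O12 as a p-methoxybenzyl ether until after the union, because a dimethyl acetal would be captured by the glycol freed on the way to the C9 aldehyde and a labile silyl ether at O12 would not survive that acid.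

**Route**

Step 1
Reactants: 1 3-(trimethylsilyl)prop-2-yn-1-ol
Product: 3 (2E)-2-ethenyl-3-(trimethylsilyl)prop-2-en-1-ol, via cyclic alkenylmagnesium alkoxide 2 (not isolated)
Conditions: CH2=CHMgCl (3.5 equiv), THF–cyclohexane, reflux; aq. NH4Cl, 0 °C
Reagents that add atoms: vinylmagnesium chloride, C=C[Mg]Cl
Why: Alkoxide-directed anti-carbomagnesiation of a propargylic alcohol: vinyl adds to the carbon next to the carbinol and magnesium to the silicon-bearing carbon inside a five-membered oxamagnesacycle, so protonation leaves SiMe3 cis to the vinyl branch (C3) and trans to C15.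

Step 2
Reactants: 3 (2E)-2-ethenyl-3-(trimethylsilyl)prop-2-en-1-ol
Product: 4 tert-butyldiphenylsilyl ether of 3
Conditions: TBDPSCl, imidazole, CH2Cl2, rt
Reagents that add atoms: tert-butyl(chloro)diphenylsilane, CC(C)(C)[Si](Cl)(c1ccccc1)c1ccccc1
Why: Standard imidazole-mediated silylation of a primary allylic alcohol; this silyl ether is chosen to outlast every later triethylsilyl cleavage.

Step 3
Reactants: 4 tert-butyldiphenylsilyl ether of 3
Product: 6 (3E)-3-{[tert-butyl(diphenyl)silyl]oxymethyl}-4-(trimethylsilyl)but-3-en-1-ol, via B-alkyl-9-borabicyclononane 5 (not isolated)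
Conditions: 9-BBN (1.3 equiv), THF, 0 °C to rt; NaOH, H2O2, 0 °C
Reagents that add atoms: 9-borabicyclo[3.3.1]nonane, B1C2CCCC1CCC2 (in 5 only); hydrogen peroxide, OO
Why: Anti-Markovnikov hydroboration–oxidation: 9-BBN puts boron on the unhindered CH2 terminus of the monosubstituted alkene of the diene and leaves the trisubstituted vinylsilane untouched.

Step 4
Reactants: 6 homoallylic alcohol
Product: 7 tert-butyl{[(2E)-2-(2-iodoethyl)-3-(trimethylsilyl)prop-2-en-1-yl]oxy}diphenylsilane
Conditions: PPh3, I2, imidazole, CH2Cl2, 0 °C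
Reagents that add atoms: iodine, II
Why: Appel-type iodination of a primary alcohol; iodine is bound as the phosphonium salt before it can attack the vinylsilane.

Step 5
Reactants: 8 2,2-dimethoxyacetaldehyde; 9 methyl acrylate
Product: 10 methyl 3-hydroxy-4,4-dimethoxy-2-methylidenebutanoate (racemic)
Conditions: DABCO (0.5 equiv), 1,4-dioxane–H2O (1:1), rt
Reagents that add atoms: none
Why: Morita–Baylis–Hillman reaction of an activated α-alkoxy aldehyde; the racemic carbinol is erased in step 7.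

Step 6
Reactants: 10 Morita–Baylis–Hillman adduct
Product: 11 methyl 2-[(1,3-dioxolan-2-yl)(hydroxy)methyl]prop-2-enoate (racemic)
Conditions: HOCH2CH2OH (5 equiv), p-TsOH·H2O (5 mol %), toluene, 50 °C, reduced pressure (removal of MeOH)
Reagents that add atoms: ethylene glycol, OCCO
Why: Acid-catalysed transacetalisation driven by removal of methanol; the cyclic acetal resists the acid of step 11 and is not captured by neighbouring hydroxyls.

Step 7
Reactants: 11 dioxolane adduct
Product: 12 methyl (2Z)-2-(bromomethyl)-3-(1,3-dioxolan-2-yl)prop-2-enoate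
Conditions: NBS, Me2S, CH2Cl2, 0 °C to rt
Reagents that add atoms: N-bromosuccinimide, O=C1CCC(=O)N1Br
Why: Corey–Kim-type activation of the alcohol followed by SN2′ attack of bromide gives the conjugated primary allyl bromide in its thermodynamic geometry, C6 cis to CH2Br.

Step 8
Reactants: 12 allyl bromide; 13 (R)-2,2-dimethyl-1,3-dioxolane-4-carbaldehyde
Product: 15 methyl (3R,4S)-3-(1,3-dioxolan-2-yl)-4-[(4R)-2,2-dimethyl-1,3-dioxolan-4-yl]-4-hydroxy-2-methylidenebutanoate, via allylindium dibromide 14 (not isolated)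
Conditions: In powder (1.5 equiv), THF–H2O (1:1), rt
Reagents that add atoms: indium, [In] (in 14 only)
Why: Indium-mediated Barbier allylation through a six-membered chair: the C6 group cis to CH2–In sits axial and should give the 7,8-syn adduct (C6 syn to O8), and Felkin–Anh attack on the non-chelating acetonide aldehyde should put O8 anti to the dioxolane oxygen, which fixes C7 and C8 in the absolute sense required.

Step 9
Reactants: 15 hydroxy ester
Product: 16 (1S,2R)-2-(1,3-dioxolan-2-yl)-1-[(4R)-2,2-dimethyl-1,3-dioxolan-4-yl]-3-methylidenebutane-1,4-diol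
Conditions: i-Bu2AlH (4 equiv), CH2Cl2, −78 to −20 °C; Rochelle salt
Reagents that add atoms: none
Why: 1,2-Reduction of the 2-substituted acrylate ester by i-Bu2AlH; the acetals are inert below 0 °C.

Step 10
Reactants: 16 diol
Product: 17 O8,O12-bis(4-methoxybenzyl) ether of 16
Conditions: NaH, PMBCl, n-Bu4NI (cat.), DMF, 0 °C to rt
Reagents that add atoms: 4-methoxybenzyl chloride, COc1ccc(CCl)cc1
Why: Williamson etherification of both alkoxides under basic conditions, so no acid is present that could close the free O12–H onto C6.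

Step 11
Reactants: 17 bis-ether acetonide
Product: 19 (2S,3R)-3-(1,3-dioxolan-2-yl)-2-[(4-methoxybenzyl)oxy]-4-{[(4-methoxybenzyl)oxy]methyl}pent-4-enal, via glycol 18 (not isolated)
Conditions: H5IO6 (1.5 equiv), EtOAc, 0 °C to rt
Reagents that add atoms: none
Why: Periodic acid hydrolyses the terminal isopropylidene ketal and cleaves the freed glycol at once (Malaprade cleavage), while the aldehyde-derived dioxolane ionises far more slowly and the ethers are inert.

Step 12
Reactants: 7 homoallylic iodide; 20 methyl propiolate; 19 C9 aldehyde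
Product: 24 acyclic C9 alcohol with the C1=C10 enoate, via alkylmagnesium iodide 21 (not isolated), via alkylcopper 22 (not isolated), via α-cuprio enoate 23 (not isolated)
Conditions: Mg, Et2O, rt; CuBr·SMe2 (1.0 equiv), THF–Me2S, −45 °C; 20, −78 °C, 1 h; 19 premixed with MgBr2·OEt2 (2 equiv) in CH2Cl2, −78 °C; aq. NH4Cl, −78 °C
Reagents that add atoms: magnesium, [Mg] (in 21 only); CuBr·SMe2, CSC.Br[Cu] (copper in 22 and 23 only)
Why: The primary alkylcopper 22 adds syn across methyl propiolate at −78 °C, C2 bonding to C1 and copper to C10, so that in the α-cuprio enoate 23 the C2 chain and the metal are cis; the carbon–copper bond then adds to the MgBr2-chelated aldehyde 19 with retention, which gives the C1=C10 alkene with C2 cis to C9 and trans to C14. The closest known reaction type is the tandem conjugate addition–aldol of organocopper reagents, propiolate esters and aldehydes, which gives β-substituted α-(hydroxyalkyl)acrylates. No ring is closed. The new stereocentre C9 is controlled by the Cram chelate of magnesium between the aldehyde oxygen and the O8 p-methoxybenzyl ether: attack on the face away from the C7 branch should give the 8,9-syn carbinol. The step needs syn addition, retention at C10 and one aldehyde face; holding the mixture at −78 °C keeps 23 carbon-bound (on warming it equilibrates through the allenolate, which would deliver the isomer with C2 trans to C9), and the chelating O8 ether secures the face.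

Step 13
Reactants: 24 C9 alcohol
Product: 25 O9-triethylsilyl ether of 24
Conditions: TESCl, imidazole, DMAP (cat.), DMF, rt
Reagents that add atoms: chlorotriethylsilane, CC[Si](Cl)(CC)CC
Why: Silylation of the hindered allylic alcohol with a silyl chloride, chosen because a silyl triflate would activate the dioxolane.

Step 14
Reactants: 25 O9-silyl ether
Product: 26 O8,O12-diol
Conditions: DDQ (2.6 equiv), CH2Cl2–pH 7 buffer (10:1), 0 °C to rt
Reagents that add atoms: none
Why: Oxidative cleavage of both p-methoxybenzyl ethers by DDQ in buffered wet CH2Cl2; silyl ethers, acetal, vinylsilane and esters are inert.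

Step 15
Reactants: 26 O8,O12-diol
Product: 27 O12-triethylsilyl ether of 26
Conditions: TESCl (1.1 equiv), imidazole, CH2Cl2, −78 to −40 °C
Reagents that add atoms: chlorotriethylsilane, CC[Si](Cl)(CC)CC
Why: Selective silylation of the primary allylic O12–H over the hindered secondary O8–H at low temperature.

Step 16
Reactants: 27 O8 alcohol
Product: 28 O8 methacrylate
Conditions: methacrylic anhydride, DMAP, Et3N, CH2Cl2, 0 °C to rt
Reagents that add atoms: methacrylic anhydride, CC(=C)C(=O)OC(=O)C(C)=C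
Why: DMAP-catalysed acylation of the secondary O8–H; O9 is blocked, so no acyl migration can occur.

Step 17
Reactants: 28 alkenylsilane
Product: 29 C5 alkenyl iodide
Conditions: NIS, MeCN–ClCH2CN (4:1), 0 °C to rt, dark
Reagents that add atoms: N-iodosuccinimide, O=C1CCC(=O)N1I
Why: Electrophilic ipso-iododesilylation: NIS attacks C5 to give a tertiary β-silyl cation that loses silicon with retention, faster than it attacks the electron-poor or 1,1-disubstituted alkenes.

Step 18
Reactants: 29 dioxolane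
Product: 31 C6 aldehyde, via collidinium acetal salt 30 (not isolated)
Conditions: TESOTf (2 equiv), 2,4,6-collidine (3 equiv), CH2Cl2, 0 °C; then H2O
Reagents that add atoms: water, O; triethylsilyl triflate, CC[Si](CC)(CC)OS(=O)(=O)C(F)(F)F (in 30 only); 2,4,6-collidine, Cc1cc(C)nc(C)c1 (in 30 only)
Why: Silyl triflate–collidine opening of the aldehyde acetal to a collidinium salt, hydrolysed on adding water; silyl ethers, esters and the alkenyl iodide are inert and the medium is too weakly basic to move the β,γ-alkene into conjugation.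

Step 19
Reactants: 31 iodo aldehyde
Product: 33 ten-membered carbocyclic C6 alcohol (6R), via alkenylchromium dichloride 32 (not isolated)
Conditions: CrCl2 (10 equiv), NiCl2 (0.1 equiv), DMSO–THF, 2 mM, slow addition, rt
Reagents that add atoms: chromium dichloride, Cl[Cr]Cl (in 32 only)
Why: Nozaki–Hiyama–Kishi reaction: zerovalent nickel inserts into the alkenyl iodide, the alkenyl group passes to trivalent chromium with retention and adds to the C6 aldehyde, closing ring A at C5–C6 under high dilution with both ring-cis alkenes bending the chain; Felkin–Anh attack anti to the C7–C8 bond should place O6 trans to the C7 side chain (6R).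

Step 20
Reactants: 33 macrocyclic alcohol
Product: 34 O6,O12-diol
Conditions: PPTS (0.2 equiv), MeOH–CH2Cl2 (1:4), −10 °C
Reagents that add atoms: none
Why: Acid-catalysed methanolysis removes the primary allylic triethylsilyl ether faster than the hindered secondary one at O9 and far faster than the tert-butyldiphenylsilyl ether.

Step 21
Reactants: 34 O6,O12-diol
Product: 37 6,12-lactone, via enal 35 (not isolated), via lactol 36 (not isolated)
Conditions: TEMPO (0.3 equiv), PhI(OAc)2 (3 equiv), CH2Cl2, rt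
Reagents that add atoms: none
Why: TEMPO/PhI(OAc)2 oxidative lactonisation: the primary allylic alcohol is oxidised to the enal, O6–H closes the five-membered lactol of ring B and this is oxidised to the lactone, while O9 stays silylated so that it cannot compete for C12.

Step 22
Reactants: 37 lactone
Product: 38 C9 alcohol
Conditions: HF·pyridine, pyridine, THF, 0 °C
Reagents that add atoms: none
Why: Fluoride cleavage of the secondary triethylsilyl ether with buffered HF·pyridine, which the primary tert-butyldiphenylsilyl ether survives; the acidic medium suppresses O8-to-O9 acyl migration.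

Step 23
Reactants: 38 C9 alcohol
Product: 39 O9 acetate
Conditions: Ac2O, pyridine, DMAP (cat.), CH2Cl2, 0 °C
Reagents that add atoms: acetic anhydride, CC(=O)OC(C)=O
Why: DMAP-catalysed acetylation of the only free hydroxyl.

Step 24
Reactants: 39 O9 acetate
Product: 40 target CNP0179134.2
Conditions: HF·pyridine (excess), THF, 0 °C to rt
Reagents that add atoms: none
Why: Fluoride cleavage of the primary allylic tert-butyldiphenylsilyl ether under conditions that spare the three esters and the α-methylene lactone.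

**Compound list**
1 | 3-(trimethylsilyl)prop-2-yn-1-ol | C[Si](C)(C)C#CCO | starting material
2 | 3-ethenyl-4-(trimethylsilyl)-2,5-dihydro-1,2-oxamagnesole (cyclic alkenylmagnesium alkoxide) | C=CC1=C([Si](C)(C)C)[Mg]OC1 | intermediate
3 | (2E)-2-ethenyl-3-(trimethylsilyl)prop-2-en-1-ol | C=C/C(CO)=C\[Si](C)(C)C | intermediate
4 | tert-butyl{[(2E)-2-ethenyl-3-(trimethylsilyl)prop-2-en-1-yl]oxy}diphenylsilane | C=C/C(CO[Si](c1ccccc1)(c1ccccc1)C(C)(C)C)=C\[Si](C)(C)C | intermediate
5 | B-alkyl-9-borabicyclononane adduct of 4 (boron on C2) | C[Si](C)(C)/C=C(/CO[Si](c1ccccc1)(c1ccccc1)C(C)(C)C)CCB1C2CCCC1CCC2 | intermediate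
6 | (3E)-3-{[tert-butyl(diphenyl)silyl]oxymethyl}-4-(trimethylsilyl)but-3-en-1-ol | OCC/C(CO[Si](c1ccccc1)(c1ccccc1)C(C)(C)C)=C\[Si](C)(C)C | intermediate
7 | tert-butyl{[(2E)-2-(2-iodoethyl)-3-(trimethylsilyl)prop-2-en-1-yl]oxy}diphenylsilane | ICC/C(CO[Si](c1ccccc1)(c1ccccc1)C(C)(C)C)=C\[Si](C)(C)C | intermediate
8 | 2,2-dimethoxyacetaldehyde | COC(OC)C=O | starting material
9 | methyl acrylate | C=CC(=O)OC | starting material
10 | methyl 3-hydroxy-4,4-dimethoxy-2-methylidenebutanoate (racemic) | COC(OC)C(O)C(=C)C(=O)OC | intermediate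
11 | methyl 2-[(1,3-dioxolan-2-yl)(hydroxy)methyl]prop-2-enoate (racemic) | OC(C1OCCO1)C(=C)C(=O)OC | intermediate
12 | methyl (2Z)-2-(bromomethyl)-3-(1,3-dioxolan-2-yl)prop-2-enoate | COC(=O)/C(CBr)=C/C1OCCO1 | intermediate
13 | (R)-2,2-dimethyl-1,3-dioxolane-4-carbaldehyde ((R)-glyceraldehyde acetonide) | CC1(C)OC[C@@H](O1)C=O | starting material
14 | allylindium dibromide from 12 (indium on the CH2 carbon) | COC(=O)/C(C[In](Br)Br)=C/C1OCCO1 | intermediate
15 | methyl (3R,4S)-3-(1,3-dioxolan-2-yl)-4-[(4R)-2,2-dimethyl-1,3-dioxolan-4-yl]-4-hydroxy-2-methylidenebutanoate | CC1(C)OC[C@@H](O1)[C@@H](O)[C@H](C1OCCO1)C(=C)C(=O)OC | intermediate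
16 | (1S,2R)-2-(1,3-dioxolan-2-yl)-1-[(4R)-2,2-dimethyl-1,3-dioxolan-4-yl]-3-methylidenebutane-1,4-diol | CC1(C)OC[C@@H](O1)[C@@H](O)[C@H](C1OCCO1)C(=C)CO | intermediate
17 | (4R)-4-[(1S,2R)-2-(1,3-dioxolan-2-yl)-1-[(4-methoxybenzyl)oxy]-3-{[(4-methoxybenzyl)oxy]methyl}but-3-en-1-yl]-2,2-dimethyl-1,3-dioxolane | CC1(C)OC[C@@H](O1)[C@@H](OCc1ccc(OC)cc1)[C@H](C1OCCO1)C(=C)COCc1ccc(OC)cc1 | intermediate
18 | (2R,3S,4R)-4-(1,3-dioxolan-2-yl)-3-[(4-methoxybenzyl)oxy]-5-{[(4-methoxybenzyl)oxy]methyl}hex-5-ene-1,2-diol | OC[C@@H](O)[C@@H](OCc1ccc(OC)cc1)[C@H](C1OCCO1)C(=C)COCc1ccc(OC)cc1 | intermediate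
19 | (2S,3R)-3-(1,3-dioxolan-2-yl)-2-[(4-methoxybenzyl)oxy]-4-{[(4-methoxybenzyl)oxy]methyl}pent-4-enal | O=C[C@@H](OCc1ccc(OC)cc1)[C@H](C1OCCO1)C(=C)COCc1ccc(OC)cc1 | intermediate
20 | methyl propiolate | C#CC(=O)OC | starting material
21 | alkylmagnesium iodide from 7 (magnesium on C2) | I[Mg]CC/C(CO[Si](c1ccccc1)(c1ccccc1)C(C)(C)C)=C\[Si](C)(C)C | intermediate
22 | alkylcopper from 21 (copper on C2) | [Cu]CC/C(CO[Si](c1ccccc1)(c1ccccc1)C(C)(C)C)=C\[Si](C)(C)C | intermediate
23 | α-cuprio enoate (copper on C10, cis to the C2 chain) | COC(=O)/C([Cu])=C/CC/C(CO[Si](c1ccccc1)(c1ccccc1)C(C)(C)C)=C\[Si](C)(C)C | intermediate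
24 | methyl (2E,6E)-6-{[tert-butyl(diphenyl)silyl]oxymethyl}-2-[(1S,2S,3R)-3-(1,3-dioxolan-2-yl)-1-hydroxy-2-[(4-methoxybenzyl)oxy]-4-{[(4-methoxybenzyl)oxy]methyl}pent-4-en-1-yl]-7-(trimethylsilyl)hepta-2,6-dienoate | C[Si](C)(C)/C=C(/CO[Si](c1ccccc1)(c1ccccc1)C(C)(C)C)CC/C=C(/C(=O)OC)[C@H](O)[C@@H](OCc1ccc(OC)cc1)[C@H](C1OCCO1)C(=C)COCc1ccc(OC)cc1 | intermediate
25 | O9-triethylsilyl ether of 24 (9S,8S,7R) | C[Si](C)(C)/C=C(/CO[Si](c1ccccc1)(c1ccccc1)C(C)(C)C)CC/C=C(/C(=O)OC)[C@H](O[Si](CC)(CC)CC)[C@@H](OCc1ccc(OC)cc1)[C@H](C1OCCO1)C(=C)COCc1ccc(OC)cc1 | intermediate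
26 | O8,O12-diol from 25 (both p-methoxybenzyl groups removed) | C[Si](C)(C)/C=C(/CO[Si](c1ccccc1)(c1ccccc1)C(C)(C)C)CC/C=C(/C(=O)OC)[C@H](O[Si](CC)(CC)CC)[C@@H](O)[C@H](C1OCCO1)C(=C)CO | intermediate
27 | O9,O12-bis(triethylsilyl) ether with free O8–H | C[Si](C)(C)/C=C(/CO[Si](c1ccccc1)(c1ccccc1)C(C)(C)C)CC/C=C(/C(=O)OC)[C@H](O[Si](CC)(CC)CC)[C@@H](O)[C@H](C1OCCO1)C(=C)CO[Si](CC)(CC)CC | intermediate
28 | O8 methacrylate of 27 | C[Si](C)(C)/C=C(/CO[Si](c1ccccc1)(c1ccccc1)C(C)(C)C)CC/C=C(/C(=O)OC)[C@H](O[Si](CC)(CC)CC)[C@@H](OC(=O)C(C)=C)[C@H](C1OCCO1)C(=C)CO[Si](CC)(CC)CC | intermediate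
29 | C5 alkenyl iodide (iodine cis to C3) | I/C=C(/CO[Si](c1ccccc1)(c1ccccc1)C(C)(C)C)CC/C=C(/C(=O)OC)[C@H](O[Si](CC)(CC)CC)[C@@H](OC(=O)C(C)=C)[C@H](C1OCCO1)C(=C)CO[Si](CC)(CC)CC | intermediate
30 | C6 N-collidinium O-[2-(triethylsilyloxy)ethyl] acetal triflate (C6 epimers) | I/C=C(/CO[Si](c1ccccc1)(c1ccccc1)C(C)(C)C)CC/C=C(/C(=O)OC)[C@H](O[Si](CC)(CC)CC)[C@@H](OC(=O)C(C)=C)[C@H](C(OCCO[Si](CC)(CC)CC)[n+]1c(C)cc(C)cc1C)C(=C)CO[Si](CC)(CC)CC.[O-]S(=O)(=O)C(F)(F)F | intermediate
31 | C6 aldehyde with C5 alkenyl iodide (7R,8S,9S) | I/C=C(/CO[Si](c1ccccc1)(c1ccccc1)C(C)(C)C)CC/C=C(/C(=O)OC)[C@H](O[Si](CC)(CC)CC)[C@@H](OC(=O)C(C)=C)[C@H](C=O)C(=C)CO[Si](CC)(CC)CC | intermediate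
32 | C5 alkenylchromium dichloride from 31 | Cl[Cr](Cl)/C=C(/CO[Si](c1ccccc1)(c1ccccc1)C(C)(C)C)CC/C=C(/C(=O)OC)[C@H](O[Si](CC)(CC)CC)[C@@H](OC(=O)C(C)=C)[C@H](C=O)C(=C)CO[Si](CC)(CC)CC | intermediate
33 | methyl (1(10)E,4E,6R,7S,8S,9S)-15-[tert-butyl(diphenyl)silyl]oxy-6-hydroxy-8-(methacryloyloxy)-9,12-bis(triethylsilyloxy)germacra-1(10),4,11(13)-trien-14-oate | C=C(C)C(=O)O[C@H]1[C@@H](C(=C)CO[Si](CC)(CC)CC)[C@H](O)/C=C(/CO[Si](c2ccccc2)(c2ccccc2)C(C)(C)C)CC/C=C(/C(=O)OC)[C@@H]1O[Si](CC)(CC)CC | intermediate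
34 | O6,O12-diol of 33 (O9 triethylsilyl kept) | C=C(C)C(=O)O[C@H]1[C@@H](C(=C)CO)[C@H](O)/C=C(/CO[Si](c2ccccc2)(c2ccccc2)C(C)(C)C)CC/C=C(/C(=O)OC)[C@@H]1O[Si](CC)(CC)CC | intermediate
35 | C12 enal of 34 | C=C(C)C(=O)O[C@H]1[C@@H](C(=C)C=O)[C@H](O)/C=C(/CO[Si](c2ccccc2)(c2ccccc2)C(C)(C)C)CC/C=C(/C(=O)OC)[C@@H]1O[Si](CC)(CC)CC | intermediate
36 | 6,12-lactol (C12 epimers) | C=C(C)C(=O)O[C@H]1[C@H]2C(=C)C(O)O[C@@H]2/C=C(/CO[Si](c3ccccc3)(c3ccccc3)C(C)(C)C)CC/C=C(/C(=O)OC)[C@@H]1O[Si](CC)(CC)CC | intermediate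
37 | 6,12-lactone with O9 triethylsilyl and O15 tert-butyldiphenylsilyl ethers (6R,7S,8S,9S) | C=C(C)C(=O)O[C@H]1[C@H]2C(=C)C(=O)O[C@@H]2/C=C(/CO[Si](c3ccccc3)(c3ccccc3)C(C)(C)C)CC/C=C(/C(=O)OC)[C@@H]1O[Si](CC)(CC)CC | intermediate
38 | 6,12-lactone with free O9–H | C=C(C)C(=O)O[C@H]1[C@H]2C(=C)C(=O)O[C@@H]2/C=C(/CO[Si](c3ccccc3)(c3ccccc3)C(C)(C)C)CC/C=C(/C(=O)OC)[C@@H]1O | intermediate
39 | O9 acetate with O15 tert-butyldiphenylsilyl ether | C=C(C)C(=O)O[C@H]1[C@H]2C(=C)C(=O)O[C@@H]2/C=C(/CO[Si](c3ccccc3)(c3ccccc3)C(C)(C)C)CC/C=C(/C(=O)OC)[C@@H]1OC(C)=O | intermediate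
40 | CNP0179134.2: methyl (1(10)E,4E,6R,7S,8S,9S)-9-acetoxy-15-hydroxy-8-(methacryloyloxy)-12-oxo-6,12-epoxygermacra-1(10),4,11(13)-trien-14-oate | C=C(C)C(=O)O[C@H]1[C@H]2C(=C)C(=O)O[C@@H]2/C=C(/CO)CC/C=C(/C(=O)OC)[C@@H]1OC(C)=O | target

**Step count:** 24 steps in total. The longest linear sequence is 20 steps (steps 5–11, 12, 13–24); the iodide branch (steps 1–4) joins at step 12.

**Steps most likely to fail**

1. Step 12. The α-cuprio enoate may equilibrate through its allenolate before it is captured, which would deliver the alkene isomer with C2 trans to C9. The hindered aldehyde may also be captured slowly, or attacked without chelation. The fallback sets out from 7 and 19 and comes back at 24, and fixes the alkene geometry by a syn-hydrometalation instead. Iodide 7 is displaced by lithium acetylide–ethylenediamine (LiC≡CH·H2NCH2CH2NH2, DMSO) to give the terminal alkyne F1. Its bromozinc acetylide (n-BuLi, then ZnBr2) adds to 19 under chelation control to give the 8,9-syn propargylic alcohol F2. PdCl2(PPh3)2-catalysed syn-hydrostannation with Bu3SnH places tin on C10, next to the carbinol, to give the alkenylstannane F3. Iodine converts this with retention into the alkenyl iodide F4. Methoxycarbonylation (CO, MeOH, Et3N, Pd(PPh3)4, zerovalent palladium) then gives 24.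

2. Step 19. Ring closure may be slow and lose material to oligomers, the β,γ-unsaturated aldehyde may epimerise at C7, or the alkenylchromium may add to the wrong aldehyde face. The fallback sets out from 31 and comes back at 33; the ring is still closed with CrCl2/NiCl2, but C6 is then set by a reagent and not by the substrate. The alcohol mixture, whose unwanted component is the 6-epimer of 33 F5, is oxidised with Dess–Martin periodinane/NaHCO3 to the ring enone F6. This is reduced with a CBS oxazaborolidine and catecholborane at −78 °C, the catalyst enantiomer being chosen to deliver hydride to the face that gives 33.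

3. Step 8. The open coordination sphere of indium may give poor simple diastereoselectivity (7,8-syn versus anti) or poor Felkin selectivity. The fallback sets out from 11 and comes back at 15, and uses a boron reagent with a tight cyclic transition state. Alcohol 11 is acetylated (Ac2O, DMAP) to the Morita–Baylis–Hillman acetate F7. CuCl/Xantphos/KOt-Bu-catalysed SN2′ borylation with B2pin2 gives the allylboronate F8, with the acetal cis to CH2B. Uncatalysed allylboration of 13 in toluene at 80 °C through the closed six-membered chair then gives 15.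

**Further compounds**
F1 | step 12 | tert-butyl{[(2E)-2-(but-3-yn-1-yl)-3-(trimethylsilyl)prop-2-en-1-yl]oxy}diphenylsilane | C#CCC/C(CO[Si](c1ccccc1)(c1ccccc1)C(C)(C)C)=C\[Si](C)(C)C
F2 | step 12 | 8,9-syn C9 propargylic alcohol (C1≡C10 alkyne, otherwise as 24 without the ester) | C[Si](C)(C)/C=C(/CO[Si](c1ccccc1)(c1ccccc1)C(C)(C)C)CCC#C[C@H](O)[C@@H](OCc1ccc(OC)cc1)[C@H](C1OCCO1)C(=C)COCc1ccc(OC)cc1
F3 | step 12 | C10 tributylstannyl alkene (tin trans to C2) | C[Si](C)(C)/C=C(/CO[Si](c1ccccc1)(c1ccccc1)C(C)(C)C)CC/C=C(/[Sn](CCCC)(CCCC)CCCC)[C@H](O)[C@@H](OCc1ccc(OC)cc1)[C@H](C1OCCO1)C(=C)COCc1ccc(OC)cc1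
F4 | step 12 | C10 iodoalkene (iodine trans to C2) | C[Si](C)(C)/C=C(/CO[Si](c1ccccc1)(c1ccccc1)C(C)(C)C)CC/C=C(/I)[C@H](O)[C@@H](OCc1ccc(OC)cc1)[C@H](C1OCCO1)C(=C)COCc1ccc(OC)cc1
F5 | step 19 | 6-epimer of 33 (6S) | C=C(C)C(=O)O[C@H]1[C@@H](C(=C)CO[Si](CC)(CC)CC)[C@@H](O)/C=C(/CO[Si](c2ccccc2)(c2ccccc2)C(C)(C)C)CC/C=C(/C(=O)OC)[C@@H]1O[Si](CC)(CC)CC
F6 | step 19 | C6 ring enone (6-oxo analogue of 33) | C=C(C)C(=O)O[C@H]1[C@@H](C(=C)CO[Si](CC)(CC)CC)C(=O)/C=C(/CO[Si](c2ccccc2)(c2ccccc2)C(C)(C)C)CC/C=C(/C(=O)OC)[C@@H]1O[Si](CC)(CC)CC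
F7 | step 8 | methyl 2-[acetoxy(1,3-dioxolan-2-yl)methyl]prop-2-enoate | CC(=O)OC(C1OCCO1)C(=C)C(=O)OC
F8 | step 8 | methyl (2E)-3-(1,3-dioxolan-2-yl)-2-[(4,4,5,5-tetramethyl-1,3,2-dioxaborolan-2-yl)methyl]prop-2-enoate | COC(=O)/C(CB1OC(C)(C)C(C)(C)O1)=C/C1OCCO1
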